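**Retrosynthetic overview**
1. Ring A (C1 CO2Me, C2 OAr, C3 OMe, C4 Cl, C5 OH, C6 H) has its chlorine at C4 between the oxygenated carbons C3 and C5, so C4 is treated as the active methylene of a cyclohexane-1,3-dione that already carries the C1 ester and the C2 aryloxy group.
2. Target 17 ⇐ 4-chlororesorcinol diaryl ether 12 (benzyl ester, 5-O-silylation, 3-O-methylation, deprotection); 12 ⇐ dione 9 by 4,4-dichlorination and loss of HCl.
3. Dione 9 ⇐ aryloxyacetone 6 + dimethyl fumarate 7: Michael addition makes C1–C2, Claisen condensation makes C4–C5 and closes ring A.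
4. 6 ⇐ 2,6-dihydroxy-4-methylbenzoic acid 1 by O-alkylations only, so the diaryl ether oxygen is never made by aryl–O coupling. The ring-B carboxyl is freed before the annulation, because an ortho ester would be acylated by the same enolate (Dieckmann closure to a 2-acetyl-3-hydroxybenzofuran), whereas a carboxylate cannot be.
5. Ring order: ring B is bought with 1; ring A is built in step 5 and aromatised in step 7.

Key step: step 5

Remark: the target has no stereocentre and no configurationally stable axis, so it is one achiral compound and no enantiocontrol is needed; the two stereocentres made in step 5 are erased in step 7.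

Step 1
Reactants: 1 2,6-dihydroxy-4-methylbenzoic acid
Product: 2 allyl 2,6-dihydroxy-4-methylbenzoate
Conditions: allyl bromide (1.1 equiv), KHCO3 (1.1 equiv), DMF, rt
Reagents that add atoms: allyl bromide, C=CCBr
Why: Carboxylate O-alkylation (SN2 esterification), in which bicarbonate ionises only the carboxylic acid and leaves the two hydrogen-bonded phenols untouched.

Step 2
Reactants: 2 allyl 2,6-dihydroxy-4-methylbenzoate
Product: 3 allyl 2-(benzyloxy)-6-hydroxy-4-methylbenzoate
Conditions: BnBr (1.05 equiv), K2CO3 (1.1 equiv), acetone, reflux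
Reagents that add atoms: benzyl bromide, BrCc1ccccc1
Why: Williamson ether synthesis on two equivalent hydroxyls that should stop at the mono-ether, because the remaining hydroxyl is held in a strong hydrogen bond to the ester carbonyl and is alkylated much more slowly.

Step 3
Reactants: 3 allyl 2-(benzyloxy)-6-hydroxy-4-methylbenzoate; 4 chloroacetone
Product: 5 allyl 2-(benzyloxy)-4-methyl-6-(2-oxopropoxy)benzoate
Conditions: 4 (1.5 equiv), K2CO3 (2 equiv), KI (0.1 equiv), acetone, 50 °C
Reagents that add atoms: none
Why: Williamson alkylation of the chelated phenol by the highly SN2-reactive α-halo ketone with Finkelstein activation by iodide; carbonate in acetone is too weak to enolise the product ketone, so no Dieckmann closure onto the ortho ester is expected here.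

Step 4
Reactants: 5 allyl 2-(benzyloxy)-4-methyl-6-(2-oxopropoxy)benzoate
Product: 6 2-(benzyloxy)-4-methyl-6-(2-oxopropoxy)benzoic acid
Conditions: Pd(PPh3)4 (3 mol %), morpholine (3 equiv), THF, rt; 1 M HCl work-up
Reagents that add atoms: none
Why: Tsuji–Trost deallylation, in which Pd(0) ionises the ester at the allylic C–O bond so that the hindered di-ortho-substituted acyl carbon is not attacked, and morpholine traps the π-allyl; the benzyl ether and the ketone are inert.

Step 5
Reactants: 6 2-(benzyloxy)-4-methyl-6-(2-oxopropoxy)benzoic acid; 7 dimethyl fumarate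
Product: 9 2-(benzyloxy)-6-{[2-(methoxycarbonyl)-4,6-dioxocyclohexyl]oxy}-4-methylbenzoic acid, via Michael adduct 8 (not isolated)
Conditions: KOtBu (2.2 equiv), THF–t-BuOH (10:1), −40 °C; 7 (1.2 equiv) added slowly, −40 °C → rt; 1 M HCl quench
Reagents that add atoms: none
Why: The carboxylate–enolate dianion of 6, equilibrated to the more acidic aryloxy-stabilised enolate, adds through its oxygen-bearing carbon to dimethyl fumarate (C1–C2), and after proton transfer the ketone-methyl enolate acylates the ester 1,5 to it (C4–C5) with loss of methoxide, which deprotonates the product; this is the tandem Michael–Claisen (acetonylsuccinate-type) synthesis of 3,5-dioxocyclohexanecarboxylates. Ring A closes in the 6-(enolendo)-exo-trig mode, whereas closure onto the nearer ester would be a disfavoured 5-(enolendo)-exo-trig process. The two new stereocentres (C1 and C2) are not controlled and need not be, since both become sp2 carbons in step 7, so 9 is carried on as a diastereomer (and keto–enol) mixture. The step needs donation from the aryloxy carbon and not the methyl, which thermodynamic enolate formation in the presence of t-BuOH as proton shuttle should secure, and six- over five-ring acylation, which the Baldwin preference and the stability of the six-membered dione enolate should secure. It also needs the C2 aryloxide not to be lost by β-elimination, which a hindered alkoxide at low temperature should limit by keeping the C1 ester enolate population small, while the product is protected as its dione enolate. The ring-B carboxyl is deliberately present as a carboxylate, which the enolate cannot acylate, whereas an ortho ester would divert the enolate into a Dieckmann closure to a 2-acetyl-3-hydroxybenzofuran.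

Step 6
Reactants: 9 2-(benzyloxy)-6-{[2-(methoxycarbonyl)-4,6-dioxocyclohexyl]oxy}-4-methylbenzoic acid
Product: 11 2-(benzyloxy)-6-{[3,3-dichloro-6-(methoxycarbonyl)-2,4-dioxocyclohexyl]oxy}-4-methylbenzoic acid, via 4-chloro dione 10 (not isolated)
Conditions: NCS (2.1 equiv), MeCN, 0 °C → rt
Reagents that add atoms: N-chlorosuccinimide, O=C1CCC(=O)N1Cl
Why: Electrophilic α-chlorination of the enolised 1,3-dione at C4, its only doubly activated carbon; the 4-chloro dione 10 is still enolic and takes the second chlorine at the same carbon, and NCS under these conditions should not chlorinate ring B.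

Step 7
Reactants: 11 2-(benzyloxy)-6-{[3,3-dichloro-6-(methoxycarbonyl)-2,4-dioxocyclohexyl]oxy}-4-methylbenzoic acid
Product: 12 2-(benzyloxy)-6-[3-chloro-2,4-dihydroxy-6-(methoxycarbonyl)phenoxy]-4-methylbenzoic acid
Conditions: HCl (4 M in dioxane, 1 equiv), DMF, 70 °C
Reagents that add atoms: none
Why: Dehydrochlorinative aromatisation of a 2,2-dichlorocyclohexane-1,3-dione to a 2-chlororesorcinol: acid-promoted enolisation towards C6 sets up a 1,4-elimination of HCl (C1–H, acidified by the ester, and C4–Cl), and tautomerisation of the dienone fixes chlorine between the two hydroxyls.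

Step 8
Reactants: 12 2-(benzyloxy)-6-[3-chloro-2,4-dihydroxy-6-(methoxycarbonyl)phenoxy]-4-methylbenzoic acid
Product: 13 benzyl 2-(benzyloxy)-6-[3-chloro-2,4-dihydroxy-6-(methoxycarbonyl)phenoxy]-4-methylbenzoate
Conditions: BnBr (1.05 equiv), KHCO3 (1.0 equiv), DMF, rt
Reagents that add atoms: benzyl bromide, BrCc1ccccc1
Why: Carboxylate O-alkylation, in which one equivalent of bicarbonate ionises only the carboxylic acid (several pKa units more acidic than the chlorophenols) and benzylation occurs at oxygen, away from the hindered acyl carbon.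

Step 9
Reactants: 13 benzyl 2-(benzyloxy)-6-[3-chloro-2,4-dihydroxy-6-(methoxycarbonyl)phenoxy]-4-methylbenzoate
Product: 14 benzyl 2-(benzyloxy)-6-{3-chloro-2-hydroxy-6-(methoxycarbonyl)-4-[(triisopropylsilyl)oxy]phenoxy}-4-methylbenzoate
Conditions: TIPSCl (1.05 equiv), imidazole (2.5 equiv), DMF, 0 °C
Reagents that add atoms: triisopropylsilyl chloride, CC(C)[Si](Cl)(C(C)C)C(C)C
Why: Sterically controlled silylation, in which the 5-hydroxyl has one ortho substituent (Cl) while the 3-hydroxyl is flanked by chlorine and the bulky aryloxy group, so the large silyl group should go to O5.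

Step 10
Reactants: 14 benzyl 2-(benzyloxy)-6-{3-chloro-2-hydroxy-6-(methoxycarbonyl)-4-[(triisopropylsilyl)oxy]phenoxy}-4-methylbenzoate
Product: 15 benzyl 2-(benzyloxy)-6-{3-chloro-2-methoxy-6-(methoxycarbonyl)-4-[(triisopropylsilyl)oxy]phenoxy}-4-methylbenzoate
Conditions: MeI (3 equiv), K2CO3 (1.5 equiv), dry acetone, 40 °C
Reagents that add atoms: iodomethane, CI
Why: Williamson O-methylation of the only free phenol; methyl iodide is small enough to reach the flanked 3-phenoxide, and anhydrous carbonate in acetone should leave the aryl TIPS ether and both esters intact.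

Step 11
Reactants: 15 benzyl 2-(benzyloxy)-6-{3-chloro-2-methoxy-6-(methoxycarbonyl)-4-[(triisopropylsilyl)oxy]phenoxy}-4-methylbenzoate
Product: 16 benzyl 2-(benzyloxy)-6-[3-chloro-4-hydroxy-2-methoxy-6-(methoxycarbonyl)phenoxy]-4-methylbenzoate
Conditions: TBAF (1.1 equiv), AcOH (1.1 equiv), THF, 0 °C
Reagents that add atoms: none
Why: Fluoride-induced cleavage of the aryl silyl ether, buffered with acetic acid so that the liberated phenoxide does not attack the esters.

Step 12
Reactants: 16 benzyl 2-(benzyloxy)-6-[3-chloro-4-hydroxy-2-methoxy-6-(methoxycarbonyl)phenoxy]-4-methylbenzoate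
Product: 17 2-[3-chloro-4-hydroxy-2-methoxy-6-(methoxycarbonyl)phenoxy]-6-hydroxy-4-methylbenzoic acid
Conditions: H2 (1 atm), 10% Pd/C, EtOAc, rt, stopped when 16 is consumed
Reagents that add atoms: none
Why: Catalytic hydrogenolysis of the benzyl ether and benzyl ester, where benzylic C–O cleavage under neutral conditions at 1 atm should be much faster than aryl C–Cl hydrogenolysis; the methyl ester and methyl ether are inert.

**Compound list**
1 | 2,6-dihydroxy-4-methylbenzoic acid | Cc1cc(O)c(C(=O)O)c(O)c1 | starting material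
2 | allyl 2,6-dihydroxy-4-methylbenzoate | C=CCOC(=O)c1c(O)cc(C)cc1O | intermediate
3 | allyl 2-(benzyloxy)-6-hydroxy-4-methylbenzoate | C=CCOC(=O)c1c(O)cc(C)cc1OCc1ccccc1 | intermediate
4 | chloroacetone (1-chloropropan-2-one) | CC(=O)CCl | starting material
5 | allyl 2-(benzyloxy)-4-methyl-6-(2-oxopropoxy)benzoate | C=CCOC(=O)c1c(OCC(C)=O)cc(C)cc1OCc1ccccc1 | intermediate
6 | 2-(benzyloxy)-4-methyl-6-(2-oxopropoxy)benzoic acid | CC(=O)COc1cc(C)cc(OCc2ccccc2)c1C(=O)O | intermediate
7 | dimethyl fumarate (E) | COC(=O)/C=C/C(=O)OC | starting material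
8 | dimethyl 2-{1-[3-(benzyloxy)-2-carboxy-5-methylphenoxy]-2-oxopropyl}butanedioate (Michael adduct, diastereomer mixture, not isolated) | CC(=O)C(Oc1cc(C)cc(OCc2ccccc2)c1C(=O)O)C(CC(=O)OC)C(=O)OC | intermediate
9 | 2-(benzyloxy)-6-{[2-(methoxycarbonyl)-4,6-dioxocyclohexyl]oxy}-4-methylbenzoic acid (unassigned diastereomer mixture, enolised) | COC(=O)C1CC(=O)CC(=O)C1Oc1cc(C)cc(OCc2ccccc2)c1C(=O)O | intermediate
10 | 2-(benzyloxy)-6-{[3-chloro-6-(methoxycarbonyl)-2,4-dioxocyclohexyl]oxy}-4-methylbenzoic acid (stereoisomer mixture, enolised, not isolated) | COC(=O)C1CC(=O)C(Cl)C(=O)C1Oc1cc(C)cc(OCc2ccccc2)c1C(=O)O | intermediate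
11 | 2-(benzyloxy)-6-{[3,3-dichloro-6-(methoxycarbonyl)-2,4-dioxocyclohexyl]oxy}-4-methylbenzoic acid (diastereomer mixture) | COC(=O)C1CC(=O)C(Cl)(Cl)C(=O)C1Oc1cc(C)cc(OCc2ccccc2)c1C(=O)O | intermediate
12 | 2-(benzyloxy)-6-[3-chloro-2,4-dihydroxy-6-(methoxycarbonyl)phenoxy]-4-methylbenzoic acid | COC(=O)c1cc(O)c(Cl)c(O)c1Oc1cc(C)cc(OCc2ccccc2)c1C(=O)O | intermediate
13 | benzyl 2-(benzyloxy)-6-[3-chloro-2,4-dihydroxy-6-(methoxycarbonyl)phenoxy]-4-methylbenzoate | COC(=O)c1cc(O)c(Cl)c(O)c1Oc1cc(C)cc(OCc2ccccc2)c1C(=O)OCc1ccccc1 | intermediate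
14 | benzyl 2-(benzyloxy)-6-{3-chloro-2-hydroxy-6-(methoxycarbonyl)-4-[(triisopropylsilyl)oxy]phenoxy}-4-methylbenzoate | COC(=O)c1cc(O[Si](C(C)C)(C(C)C)C(C)C)c(Cl)c(O)c1Oc1cc(C)cc(OCc2ccccc2)c1C(=O)OCc1ccccc1 | intermediate
15 | benzyl 2-(benzyloxy)-6-{3-chloro-2-methoxy-6-(methoxycarbonyl)-4-[(triisopropylsilyl)oxy]phenoxy}-4-methylbenzoate | COC(=O)c1cc(O[Si](C(C)C)(C(C)C)C(C)C)c(Cl)c(OC)c1Oc1cc(C)cc(OCc2ccccc2)c1C(=O)OCc1ccccc1 | intermediate
16 | benzyl 2-(benzyloxy)-6-[3-chloro-4-hydroxy-2-methoxy-6-(methoxycarbonyl)phenoxy]-4-methylbenzoate | COC(=O)c1cc(O)c(Cl)c(OC)c1Oc1cc(C)cc(OCc2ccccc2)c1C(=O)OCc1ccccc1 | intermediate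
17 | 2-[3-chloro-4-hydroxy-2-methoxy-6-(methoxycarbonyl)phenoxy]-6-hydroxy-4-methylbenzoic acid | COC(=O)c1cc(O)c(Cl)c(OC)c1Oc1cc(C)cc(O)c1C(=O)O | target

**Step count**
Total: 12 steps. Longest linear sequence: 12 steps (1 → 17).

**Steps most likely to fail**

Step 5 (Michael–Claisen annulation). What may go wrong: β-elimination of the aryloxide once a proton is removed from C1, donation from the ketone methyl instead of the aryloxy carbon, or anionic oligomerisation of the fumarate. The fallback sets out from 3 and comes back at 9. It exchanges the roles of the partners, so that the donor has a single enolisable position and the Claisen acceptor is the more electrophilic α-aryloxy ester. Compound 3 is alkylated with methyl bromoacetate (K2CO3, acetone) to allyl 2-(benzyloxy)-6-(2-methoxy-2-oxoethoxy)-4-methylbenzoate F1. Deallylation with Pd(PPh3)4 and morpholine gives 2-(benzyloxy)-6-(2-methoxy-2-oxoethoxy)-4-methylbenzoic acid F2. Its carboxylate–ester enolate dianion (LiHMDS, 2.1 equiv, THF, −78 °C) should add to methyl (E)-4-oxopent-2-enoate at the carbon β to the ketone, giving dimethyl 2-[3-(benzyloxy)-2-carboxy-5-methylphenoxy]-3-(2-oxopropyl)butanedioate F3, which is not isolated. On warming, the ketone-methyl enolate should close onto the aryloxyacetate ester (C3–C4 bond, again 6-(enolendo)-exo-trig) and deliver the same dione acid 9. The enolate left by this Michael addition is a ketone enolate, which is less basic than the ester enolate of the main route, so abstraction of the C1 proton should be less likely.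

Step 7 (chlorinative aromatisation). What may go wrong: under hot acid the aryloxy group is lost, or the dichlorodione is cleaved, before HCl is eliminated. The fallback sets out from 9 and comes back at 12. One equivalent of NCS gives the 4-chloro dione 10, and one equivalent of NBS converts it into 2-(benzyloxy)-6-{[3-bromo-3-chloro-6-(methoxycarbonyl)-2,4-dioxocyclohexyl]oxy}-4-methylbenzoic acid F4. Bromide is the better leaving group, so the 1,4-elimination of HBr should proceed at room temperature with 2,4,6-collidine in DMF and give 12 with the chlorine retained.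

Step 9 (differentiation of the two ring-A hydroxyls). What may go wrong: poor site selectivity in the silylation, so that the later methylation lands on the wrong oxygen. The fallback sets out from 12 and comes back at 17, and uses the ring-B carboxyl as a tether. Lactonisation of 12 (EDC·HCl, DMAP, CH2Cl2, high dilution) can engage only the 3-hydroxyl and should give the depsidone methyl 1-(benzyloxy)-9-chloro-8-hydroxy-3-methyl-11-oxo-11H-dibenzo[b,e][1,4]dioxepine-6-carboxylate F5. The single remaining phenol is benzylated (BnBr, K2CO3, acetone) to methyl 1,8-bis(benzyloxy)-9-chloro-3-methyl-11-oxo-11H-dibenzo[b,e][1,4]dioxepine-6-carboxylate F6. Lithium benzyloxide (1.0 equiv, THF, −40 °C) should open the activated aryl lactone in preference to the methyl ester, giving the phenoxide of benzyl 2-(benzyloxy)-6-[4-(benzyloxy)-3-chloro-2-hydroxy-6-(methoxycarbonyl)phenoxy]-4-methylbenzoate F7. This is methylated in the same flask with iodomethane to benzyl 2-(benzyloxy)-6-[4-(benzyloxy)-3-chloro-2-methoxy-6-(methoxycarbonyl)phenoxy]-4-methylbenzoate F8. Hydrogenolysis (H2, Pd/C, EtOAc) then removes all three benzyl groups and gives 17.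

**Further compounds**
F1 | step 5 | allyl 2-(benzyloxy)-6-(2-methoxy-2-oxoethoxy)-4-methylbenzoate | C=CCOC(=O)c1c(OCC(=O)OC)cc(C)cc1OCc1ccccc1
F2 | step 5 | 2-(benzyloxy)-6-(2-methoxy-2-oxoethoxy)-4-methylbenzoic acid | COC(=O)COc1cc(C)cc(OCc2ccccc2)c1C(=O)O
F3 | step 5 | dimethyl 2-[3-(benzyloxy)-2-carboxy-5-methylphenoxy]-3-(2-oxopropyl)butanedioate | COC(=O)C(Oc1cc(C)cc(OCc2ccccc2)c1C(=O)O)C(CC(C)=O)C(=O)OC
F4 | step 7 | 2-(benzyloxy)-6-{[3-bromo-3-chloro-6-(methoxycarbonyl)-2,4-dioxocyclohexyl]oxy}-4-methylbenzoic acid | COC(=O)C1CC(=O)C(Cl)(Br)C(=O)C1Oc1cc(C)cc(OCc2ccccc2)c1C(=O)O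
F5 | step 9 | methyl 1-(benzyloxy)-9-chloro-8-hydroxy-3-methyl-11-oxo-11H-dibenzo[b,e][1,4]dioxepine-6-carboxylate | COC(=O)c1cc(O)c(Cl)c2OC(=O)c3c(OCc4ccccc4)cc(C)cc3Oc12
F6 | step 9 | methyl 1,8-bis(benzyloxy)-9-chloro-3-methyl-11-oxo-11H-dibenzo[b,e][1,4]dioxepine-6-carboxylate | COC(=O)c1cc(OCc5ccccc5)c(Cl)c2OC(=O)c3c(OCc4ccccc4)cc(C)cc3Oc12
F7 | step 9 | benzyl 2-(benzyloxy)-6-[4-(benzyloxy)-3-chloro-2-hydroxy-6-(methoxycarbonyl)phenoxy]-4-methylbenzoate | COC(=O)c1cc(OCc2ccccc2)c(Cl)c(O)c1Oc1cc(C)cc(OCc2ccccc2)c1C(=O)OCc1ccccc1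
F8 | step 9 | benzyl 2-(benzyloxy)-6-[4-(benzyloxy)-3-chloro-2-methoxy-6-(methoxycarbonyl)phenoxy]-4-methylbenzoate | COC(=O)c1cc(OCc2ccccc2)c(Cl)c(OC)c1Oc1cc(C)cc(OCc2ccccc2)c1C(=O)OCc1ccccc1
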